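**Retrosynthetic overview**
1. Endgame on the bicycle: desilylation, C2 acetylation and C8 methacryloylation. The ten-membered carbocycle is opened at C1=C10 (ring-closing metathesis) to give an acyclic E-alkylidenebutenolide.
2. Key disconnection: the whole 6,12-butenolide ring (C6–O and C11–C12) goes back to CO2 and a (E,Z)-bromodiene. One flask carries out Br/Li exchange, CO2 capture, anti selenolactonisation and syn selenoxide elimination.
3. Enabling feature: C11 and C6 are 1,3-related and held cis across the tetrasubstituted C7=C11 bond of the butenolide ring. C6 is allylic, and C4 is quaternary, so H6 is the only β-hydrogen. Anti addition plus syn elimination replaces H6 by O with retention, so the Z-C5=C6 diene becomes the E enol lactone, which anti lactonisation of a C5–C6 alkyne cannot give.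
4. The bromodiene comes from Negishi union of a C1–C6 alkyne with a C7–C14 bromo-triflate. In the alkyne, C2 is set by catalytic vinylzinc addition and C4 by A1,3-controlled directed epoxidation and reductive opening. In the bromo-triflate, C8 is set by an asymmetric glyoxylate-ene reaction, and its temporary 8,13-butenolide ring fixes the C7=C11 geometry.
5. Order of rings: temporary 8,13-butenolide (closed in step 3, opened in step 12), then the 6,12-butenolide (step 15), then the ten-membered ring (step 16).

Key step: step 15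

Numbering used (germacrane): C1–C10 are the ring carbons, with C1=C10, C2 carrying OAc, C4 the tertiary carbinol, C5=C6, and C8 carrying the methacrylate. C11 is the lactone α-carbon, C12 the lactone carbonyl, C13 the CH2OH carbon, C14 the methyl on C10 and C15 the methyl on C4. The target is (2R,4S,8R), 1(10)Z, 5E.
Assumption: selenenylation may occur on either face of C5=C6. One facial diastereomer of 24, 25 and F2 is drawn, and the other converges on the same alkene.

**Step 1**
Reactants: 1 isobutene; 2 methyl glyoxylate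
Product: 3 methyl (R)-2-hydroxy-4-methylpent-4-enoate
Conditions: (R)-BINOL (10 mol %), Ti(OiPr)2Cl2 (10 mol %), 4 Å molecular sieves, CH2Cl2, −30 °C
Reagents that add atoms: none
Why: Catalytic asymmetric carbonyl-ene (glyoxylate-ene) reaction in which the (R)-BINOL–titanium Lewis acid blocks one face of the aldehyde, so that the C8 carbinol should form as the R enantiomer together with the C9–C10(=CH2)–C14 methallyl unit.

**Step 2**
Reactants: 3 methyl (R)-2-hydroxy-4-methylpent-4-enoate
Product: 4 methyl (R)-2-acetoxy-4-methylpent-4-enoate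
Conditions: Ac2O, pyridine, DMAP (cat.), CH2Cl2, 0 °C → rt
Reagents that add atoms: acetic anhydride, CC(=O)OC(C)=O
Why: Routine O-acylation that brings in the two carbons destined to become C11 (acetate methyl) and C13 (acetate carbonyl) without touching C8.

**Step 3**
Reactants: 4 methyl (R)-2-acetoxy-4-methylpent-4-enoate
Product: 5 (R)-4-hydroxy-5-(2-methylallyl)furan-2(5H)-one
Conditions: LiN(SiMe3)2 (2.2 equiv), THF, −78 → 0 °C; then 1 M HCl
Reagents that add atoms: none
Why: Dieckmann condensation of the acetate enolate onto the neighbouring methyl ester (C7) closes the temporary five-membered ring in the 5-exo-trig mode, and the product is stored as its delocalised tetronate anion until the acid quench, which should keep C8 intact.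

**Step 4**
Reactants: 5 (R)-4-hydroxy-5-(2-methylallyl)furan-2(5H)-one
Product: 6 (R)-3-bromo-4-hydroxy-5-(2-methylallyl)furan-2(5H)-one
Conditions: NBS (1.0 equiv), CH2Cl2, 0 °C
Reagents that add atoms: N-bromosuccinimide, O=C1CCC(=O)N1Br
Why: Electrophilic bromination of the strongly nucleophilic enol carbon C11 of the vinylogous acid is much faster than attack of NBS on the isolated 1,1-disubstituted alkene.

**Step 5**
Reactants: 6 (R)-3-bromo-4-hydroxy-5-(2-methylallyl)furan-2(5H)-one
Product: 7 (R)-4-bromo-2-(2-methylallyl)-5-oxo-2,5-dihydrofuran-3-yl trifluoromethanesulfonate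
Conditions: Tf2O, iPr2NEt, CH2Cl2, −78 °C
Reagents that add atoms: triflic anhydride, O=S(=O)(OS(=O)(=O)C(F)(F)F)C(F)(F)F
Why: O-Sulfonylation of the vinylogous acid gives the enol triflate at C7, the more reactive of the two sp2 leaving groups for the later cross-coupling, and the low temperature with a hindered base should avoid deprotonation at C8.

**Step 6**
Reactants: 8 (E)-3-methylpent-2-en-4-yn-1-ol
Product: 9 (E)-3-methylpent-2-en-4-ynal
Conditions: MnO2 (excess), CH2Cl2, rt
Reagents that add atoms: none
Why: Chemoselective MnO2 oxidation of an allylic alcohol, which leaves the alkyne and the E geometry untouched.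

**Step 7**
Reactants: 9 (E)-3-methylpent-2-en-4-ynal
Product: 10 (S,E)-5-methylhepta-1,4-dien-6-yn-3-ol
Conditions: Zn(CH=CH2)2 (1.5 equiv), (−)-MIB (5 mol %), toluene, −30 °C; then water
Reagents that add atoms: divinylzinc, C=C[Zn]C=C
Why: Amino-alcohol-catalysed enantioselective addition of a vinylzinc reagent to an aldehyde, in which the (−)-MIB zinc chelate directs the vinyl group to one aldehyde face and thereby sets C2 (S descriptor here, R once C3 is reduced in step 9).

**Step 8**
Reactants: 10 (S,E)-5-methylhepta-1,4-dien-6-yn-3-ol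
Product: 11 (S)-1-[(2R,3R)-3-ethynyl-3-methyloxiran-2-yl]prop-2-en-1-ol
Conditions: mCPBA (1.05 equiv), NaHCO3, CH2Cl2, 0 °C
Reagents that add atoms: 3-chloroperbenzoic acid, O=C(OO)c1cccc(Cl)c1
Why: Hydroxyl-directed peracid epoxidation of the more substituted alkene, in which A1,3 strain between the C15 methyl group and the carbinol substituents fixes the reactive conformer (carbinol H in the alkene plane) so that oxygen is delivered syn to the OH to give the threo epoxy alcohol and thus the C4–O configuration.

**Step 9**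
Reactants: 11 (S)-1-[(2R,3R)-3-ethynyl-3-methyloxiran-2-yl]prop-2-en-1-ol
Product: 12 (3R,5S)-5-methylhept-1-en-6-yne-3,5-diol
Conditions: NaAlH2(OCH2CH2OMe)2 (3 equiv), THF, −20 → 0 °C; then aq. Rochelle salt
Reagents that add atoms: none
Why: Hydroxyl-directed reductive opening of a 2,3-epoxy alcohol, in which the aluminate bound at the C2 oxygen delivers hydride intramolecularly to C3 so that the 1,3-diol forms with the C4–O bond and both stereocentres unchanged.

**Step 10**
Reactants: 12 (3R,5S)-5-methylhept-1-en-6-yne-3,5-diol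
Product: 13 (3R,5S)-5-methyl-3,5-bis(triethylsilyloxy)hept-1-en-6-yne
Conditions: Et3SiOTf (2.5 equiv), 2,6-lutidine, CH2Cl2, −78 → 0 °C
Reagents that add atoms: triethylsilyl triflate, CC[Si](CC)(CC)OS(=O)(=O)C(F)(F)F
Why: A silyl triflate with a hindered pyridine base silylates the secondary and the tertiary alcohol alike, giving ethers that survive organolithium, zinc and aluminium reagents yet leave under mild acid or fluoride.

**Step 11**
Reactants: 13 (3R,5S)-5-methyl-3,5-bis(triethylsilyloxy)hept-1-en-6-yne; 7 (R)-4-bromo-2-(2-methylallyl)-5-oxo-2,5-dihydrofuran-3-yl trifluoromethanesulfonate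
Product: 16 (R)-3-bromo-5-(2-methylallyl)-4-[(3S,5R)-3-methyl-3,5-bis(triethylsilyloxy)hept-6-en-1-yn-1-yl]furan-2(5H)-one, via lithium acetylide 14 (not isolated), via alkynylzinc bromide 15 (not isolated)
Conditions: nBuLi (1.0 equiv), THF, −78 °C; ZnBr2 (1.1 equiv), −78 → 0 °C; 7, Pd(PPh3)4 (5 mol %), 0 °C → rt
Reagents that add atoms: none
Why: Negishi coupling of an alkynylzinc halide under zerovalent palladium catalysis, which should take place at the β-triflate (C7) rather than at the α-bromide (C11) and, being free of amine base, should spare the acidic H8.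

**Step 12**
Reactants: 16 (R)-3-bromo-5-(2-methylallyl)-4-[(3S,5R)-3-methyl-3,5-bis(triethylsilyloxy)hept-6-en-1-yn-1-yl]furan-2(5H)-one
Product: 17 (2E,4R)-2-bromo-6-methyl-3-[(3S,5R)-3-methyl-3,5-bis(triethylsilyloxy)hept-6-en-1-yn-1-yl]hepta-2,6-diene-1,4-diol
Conditions: iBu2AlH (5 equiv), CH2Cl2, −78 → 0 °C; then aq. Rochelle salt
Reagents that add atoms: none
Why: Exhaustive 1,2-reduction of the butenolide by iBu2AlH opens the temporary ring to a cis-but-2-ene-1,4-diol motif, so that the ring-enforced cis relation of C8 and C13, and hence of Br and C6, is carried into the open chain.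

**Step 13**
Reactants: 17 (2E,4R)-2-bromo-6-methyl-3-[(3S,5R)-3-methyl-3,5-bis(triethylsilyloxy)hept-6-en-1-yn-1-yl]hepta-2,6-diene-1,4-diol
Product: 18 (2E,4R)-2-bromo-6-methyl-3-[(1Z,3S,5R)-3-methyl-3,5-bis(triethylsilyloxy)hepta-1,6-dien-1-yl]hepta-2,6-diene-1,4-diol
Conditions: Zn dust activated with Cu(OAc)2 and AgNO3, THF–MeOH–H2O, 35 °C
Reagents that add atoms: none
Why: Boland reduction (activated zinc in aqueous methanol), a syn semireduction that is selective for conjugated alkynes over isolated alkenes, should give the Z-C5=C6 alkene with C4 cis to C7.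

**Step 14**
Reactants: 18 (2E,4R)-2-bromo-6-methyl-3-[(1Z,3S,5R)-3-methyl-3,5-bis(triethylsilyloxy)hepta-1,6-dien-1-yl]hepta-2,6-diene-1,4-diol
Product: 20 C13-O-TBS C8-O-TMS bis-ether of 18, via mono-TBS ether 19 (not isolated)
Conditions: tBuMe2SiCl (1.05 equiv), imidazole, CH2Cl2, 0 °C; then Me3SiCl (1.5 equiv), 0 °C
Reagents that add atoms: tert-butyldimethylsilyl chloride, CC(C)(C)[Si](C)(C)Cl; trimethylsilyl chloride, C[Si](C)(C)Cl
Why: Steric differentiation in silylation, in which the bulky TBS chloride takes only the primary allylic C13 alcohol and the small TMS chloride then caps the secondary C8 alcohol with a group that can be washed off after the next step.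

**Step 15**
Reactants: 20 C13-O-TBS C8-O-TMS bis-ether of 18; 21 carbon dioxide
Product: 27 4-[(1R)-1-hydroxy-3-methylbut-3-enyl]-3-(tert-butyldimethylsilyloxymethyl)-5-[(E,2S,4R)-2-methyl-2,4-bis(triethylsilyloxy)hex-5-enylidene]furan-2(5H)-one, via alkenyllithium 22 (not isolated), via lithium dienoate 23 (not isolated), via phenylselenolactone 24 (not isolated), via selenoxide 25 (not isolated), via trimethylsilyl ether 26 (not isolated)
Conditions: tBuLi (2.1 equiv), Et2O, −78 °C; CO2 (dry gas), −78 → −40 °C, then Ar purge; PhSeCl (1.1 equiv), THF, −78 → 0 °C; 30 % aq. H2O2, pyridine, 0 °C → rt; work-up with 5 % citric acid in MeOH–H2O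
Reagents that add atoms: carbon dioxide (21), O=C=O
Why: Bromine–lithium exchange with retention gives alkenyllithium 22, which adds to CO2 (C11–C12 bond) to give carboxylate 23 held cis to C6 by the tetrasubstituted C7=C11 bond; PhSeCl then forms a seleniranium ion on the neighbouring Z-C5=C6 alkene, the carboxylate oxygen opens it at allylic C6 (C6–O bond), and oxidation to selenoxide 25 triggers syn elimination. The closest known reaction types are carboxylation of alkenyllithiums, phenylselenolactonisation of unsaturated acids and selenoxide elimination, here simply run in one flask. The butenolide ring closes in the 5-exo mode (attack at the proximal carbon of the three-membered seleniranium ring), whereas the 6-endo alternative would need attack at C5, which is neopentyl-like next to quaternary C4 and not allylic. C5 and C6 are stereocentres only transiently: their relative configuration is fixed by anti addition to the Z alkene, both facial diastereomers are equivalent for what follows, and both centres vanish in the elimination. Because C4 bears no hydrogen, H6 is the only β-hydrogen, and anti addition followed by syn elimination amounts to replacement of H6 by oxygen with retention, so that C4 stays cis to C7 and the E enol lactone should result, the isomer that anti addition of a carboxylate to a C5–C6 alkyne cannot give. Chemoselectivity over the vinyl and methallyl groups rests on reversible selenenylation combined with the irreversible intramolecular capture that only C5=C6 offers, and the C8 oxygen is masked as a TMS ether that falls off in the citric acid work-up.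

**Step 16**
Reactants: 27 4-[(1R)-1-hydroxy-3-methylbut-3-enyl]-3-(tert-butyldimethylsilyloxymethyl)-5-[(E,2S,4R)-2-methyl-2,4-bis(triethylsilyloxy)hex-5-enylidene]furan-2(5H)-one
Product: 28 (2R,4S,8R)-8-hydroxy-2,4-bis(triethylsilyloxy)-13-(tert-butyldimethylsilyloxy)germacra-1(10)Z,5E,7(11)-trien-6,12-olide
Conditions: second-generation Hoveyda–Grubbs catalyst RuCl2(SIMes)(=CH-2-iPrOC6H4) (10 mol %), 1,4-benzoquinone (20 mol %), toluene (1 mM), 80 °C, Ar sparge
Reagents that add atoms: none
Why: Ring-closing metathesis of the vinyl and methallyl termini, which the planar E-dienolide holds close together through the cis relation of C4 and C8, should close the ten-membered ring with the trisubstituted C1=C10 alkene in the Z form that this ring size favours, while the hindered enol-lactone alkene stays inert.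

**Step 17**
Reactants: 28 (2R,4S,8R)-8-hydroxy-2,4-bis(triethylsilyloxy)-13-(tert-butyldimethylsilyloxy)germacra-1(10)Z,5E,7(11)-trien-6,12-olide
Product: 29 8-O-methacrylate of 28
Conditions: methacrylic anhydride, Et3N, DMAP, CH2Cl2, 0 °C → rt
Reagents that add atoms: methacrylic anhydride, C=C(C)C(=O)OC(=O)C(C)=C
Why: DMAP-catalysed acylation of the only free hydroxyl group (C8) proceeds with retention, and lactone migration to O8 is excluded because C12 lies trans to C8 on C7=C11.

**Step 18**
Reactants: 29 8-O-methacrylate of 28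
Product: 30 2-hydroxy compound (C2 triethylsilyl ether of 29 cleaved)
Conditions: PPTS (0.2 equiv), MeOH–CH2Cl2 (1:4), 0 °C
Reagents that add atoms: none
Why: Acid-catalysed methanolysis differentiates silyl ethers by bulk, so that the secondary allylic TES ether at C2 should go well before the tertiary TES ether at C4 and the primary TBS ether at C13.

**Step 19**
Reactants: 30 2-hydroxy compound (C2 triethylsilyl ether of 29 cleaved)
Product: 31 2-O-acetate of 30
Conditions: Ac2O, pyridine, DMAP (cat.), CH2Cl2, 0 °C
Reagents that add atoms: acetic anhydride, CC(=O)OC(C)=O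
Why: DMAP-catalysed acetylation of the single free secondary alcohol installs the C2 acetate with retention of configuration.

**Step 20**
Reactants: 31 2-O-acetate of 30
Product: 32 target CNP0122447.1
Conditions: HF·pyridine, pyridine, THF, 0 °C → rt
Reagents that add atoms: none
Why: Buffered fluoride-mediated desilylation removes the C13 TBS and C4 TES ethers under conditions that should leave both esters, the enol lactone and the tertiary allylic alcohol untouched.

**Compound list**
1 | isobutene | CC(C)=C | starting material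
2 | methyl glyoxylate | COC(=O)C=O | starting material
3 | methyl (R)-2-hydroxy-4-methylpent-4-enoate | COC(=O)[C@H](O)CC(C)=C | intermediate
4 | methyl (R)-2-acetoxy-4-methylpent-4-enoate | COC(=O)[C@H](OC(C)=O)CC(C)=C | intermediate
5 | (R)-4-hydroxy-5-(2-methylallyl)furan-2(5H)-one | C=C(C)C[C@H]1OC(=O)C=C1O | intermediate
6 | (R)-3-bromo-4-hydroxy-5-(2-methylallyl)furan-2(5H)-one | C=C(C)C[C@H]1OC(=O)C(Br)=C1O | intermediate
7 | (R)-4-bromo-2-(2-methylallyl)-5-oxo-2,5-dihydrofuran-3-yl trifluoromethanesulfonate | C=C(C)C[C@H]1OC(=O)C(Br)=C1OS(=O)(=O)C(F)(F)F | intermediate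
8 | (E)-3-methylpent-2-en-4-yn-1-ol | C#C/C(C)=C/CO | starting material
9 | (E)-3-methylpent-2-en-4-ynal | C#C/C(C)=C/C=O | intermediate
10 | (S,E)-5-methylhepta-1,4-dien-6-yn-3-ol | C#C/C(C)=C/[C@@H](O)C=C | intermediate
11 | (S)-1-[(2R,3R)-3-ethynyl-3-methyloxiran-2-yl]prop-2-en-1-ol | C#C[C@@]1(C)O[C@@H]1[C@@H](O)C=C | intermediate
12 | (3R,5S)-5-methylhept-1-en-6-yne-3,5-diol | C#C[C@@](C)(O)C[C@@H](O)C=C | intermediate
13 | (3R,5S)-5-methyl-3,5-bis(triethylsilyloxy)hept-1-en-6-yne | C#C[C@@](C)(O[Si](CC)(CC)CC)C[C@@H](O[Si](CC)(CC)CC)C=C | intermediate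
14 | lithium acetylide of 13 | [Li]C#C[C@@](C)(O[Si](CC)(CC)CC)C[C@@H](O[Si](CC)(CC)CC)C=C | intermediate
15 | alkynylzinc bromide of 13 | Br[Zn]C#C[C@@](C)(O[Si](CC)(CC)CC)C[C@@H](O[Si](CC)(CC)CC)C=C | intermediate
16 | (R)-3-bromo-5-(2-methylallyl)-4-[(3S,5R)-3-methyl-3,5-bis(triethylsilyloxy)hept-6-en-1-yn-1-yl]furan-2(5H)-one | C=C(C)C[C@H]1OC(=O)C(Br)=C1C#C[C@@](C)(O[Si](CC)(CC)CC)C[C@@H](O[Si](CC)(CC)CC)C=C | intermediate
17 | (2E,4R)-2-bromo-6-methyl-3-[(3S,5R)-3-methyl-3,5-bis(triethylsilyloxy)hept-6-en-1-yn-1-yl]hepta-2,6-diene-1,4-diol | OC/C(Br)=C(\[C@H](O)CC(C)=C)C#C[C@@](C)(O[Si](CC)(CC)CC)C[C@@H](O[Si](CC)(CC)CC)C=C | intermediate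
18 | (2E,4R)-2-bromo-6-methyl-3-[(1Z,3S,5R)-3-methyl-3,5-bis(triethylsilyloxy)hepta-1,6-dien-1-yl]hepta-2,6-diene-1,4-diol | OC/C(Br)=C(\[C@H](O)CC(C)=C)/C=C\[C@@](C)(O[Si](CC)(CC)CC)C[C@@H](O[Si](CC)(CC)CC)C=C | intermediate
19 | C13-O-TBS ether of 18 (C8 alcohol free) | CC(C)(C)[Si](C)(C)OC/C(Br)=C(\[C@H](O)CC(C)=C)/C=C\[C@@](C)(O[Si](CC)(CC)CC)C[C@@H](O[Si](CC)(CC)CC)C=C | intermediate
20 | C13-O-TBS C8-O-TMS bis-ether of 18 | CC(C)(C)[Si](C)(C)OC/C(Br)=C(\[C@H](O[Si](C)(C)C)CC(C)=C)/C=C\[C@@](C)(O[Si](CC)(CC)CC)C[C@@H](O[Si](CC)(CC)CC)C=C | intermediate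
21 | carbon dioxide | O=C=O | starting material
22 | alkenyllithium (Li in place of Br at C11 of 20) | CC(C)(C)[Si](C)(C)OC/C([Li])=C(\[C@H](O[Si](C)(C)C)CC(C)=C)/C=C\[C@@](C)(O[Si](CC)(CC)CC)C[C@@H](O[Si](CC)(CC)CC)C=C | intermediate
23 | lithium dienoate (carboxylate on C11 cis to C6; C5=C6 Z) | [Li+].CC(C)(C)[Si](C)(C)OC/C(C([O-])=O)=C(\[C@H](O[Si](C)(C)C)CC(C)=C)/C=C\[C@@](C)(O[Si](CC)(CC)CC)C[C@@H](O[Si](CC)(CC)CC)C=C | intermediate
24 | phenylselenolactone (butenolide with sp3 C6 (R) bearing the C5 (S) phenylselanyl carbon; one facial isomer drawn) | C=C(C)C[C@@H](O[Si](C)(C)C)C1=C(CO[Si](C)(C)C(C)(C)C)C(=O)O[C@H]1[C@H]([Se]c2ccccc2)[C@@](C)(O[Si](CC)(CC)CC)C[C@@H](O[Si](CC)(CC)CC)C=C | intermediate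
25 | selenoxide of 24 | C=C(C)C[C@@H](O[Si](C)(C)C)C1=C(CO[Si](C)(C)C(C)(C)C)C(=O)O[C@H]1[C@H]([Se](=O)c2ccccc2)[C@@](C)(O[Si](CC)(CC)CC)C[C@@H](O[Si](CC)(CC)CC)C=C | intermediate
26 | C8-O-TMS ether of 27 | C=C(C)C[C@@H](O[Si](C)(C)C)C1=C(CO[Si](C)(C)C(C)(C)C)C(=O)O/C1=C/[C@@](C)(O[Si](CC)(CC)CC)C[C@@H](O[Si](CC)(CC)CC)C=C | intermediate
27 | 4-[(1R)-1-hydroxy-3-methylbut-3-enyl]-3-(tert-butyldimethylsilyloxymethyl)-5-[(E,2S,4R)-2-methyl-2,4-bis(triethylsilyloxy)hex-5-enylidene]furan-2(5H)-one | C=C(C)C[C@@H](O)C1=C(CO[Si](C)(C)C(C)(C)C)C(=O)O/C1=C/[C@@](C)(O[Si](CC)(CC)CC)C[C@@H](O[Si](CC)(CC)CC)C=C | intermediate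
28 | (2R,4S,8R)-8-hydroxy-2,4-bis(triethylsilyloxy)-13-(tert-butyldimethylsilyloxy)germacra-1(10)Z,5E,7(11)-trien-6,12-olide | O[C@@H]1C/C(C)=C\[C@H](O[Si](CC)(CC)CC)C[C@](C)(O[Si](CC)(CC)CC)/C=C2/OC(=O)C(CO[Si](C)(C)C(C)(C)C)=C21 | intermediate
29 | 8-O-methacrylate of 28 | C=C(C)C(=O)O[C@@H]1C/C(C)=C\[C@H](O[Si](CC)(CC)CC)C[C@](C)(O[Si](CC)(CC)CC)/C=C2/OC(=O)C(CO[Si](C)(C)C(C)(C)C)=C21 | intermediate
30 | 2-hydroxy compound (C2 triethylsilyl ether of 29 cleaved) | C=C(C)C(=O)O[C@@H]1C/C(C)=C\[C@H](O)C[C@](C)(O[Si](CC)(CC)CC)/C=C2/OC(=O)C(CO[Si](C)(C)C(C)(C)C)=C21 | intermediate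
31 | 2-O-acetate of 30 | C=C(C)C(=O)O[C@@H]1C/C(C)=C\[C@H](OC(C)=O)C[C@](C)(O[Si](CC)(CC)CC)/C=C2/OC(=O)C(CO[Si](C)(C)C(C)(C)C)=C21 | intermediate
32 | CNP0122447.1, (2R,4S,8R)-2-acetoxy-4,13-dihydroxy-8-methacryloyloxygermacra-1(10)Z,5E,7(11)-trien-6,12-olide | C=C(C)C(=O)O[C@@H]1C/C(C)=C\[C@H](OC(C)=O)C[C@](C)(O)/C=C2/OC(=O)C(CO)=C21 | target

**Step count and risks**
Total step count: 20. Longest linear sequence: 15 steps (steps 6–20, from 8).

Step 15 is the most exposed step. The selenium electrophile may be consumed by the more accessible methallyl or vinyl groups, the ring may close in the endo sense, or base-induced elimination may compete with the pericyclic syn elimination and erode the E geometry. The fallback replaces the chalcogen chemistry with a Wacker-type oxidative lactonisation. It sets out from lithium dienoate 23, which is acidified with cold dilute H3PO4 to the free dienoic acid F1. Pd(OAc)2 (10 mol %), NaOAc and O2 in DMSO should then bring about anti oxypalladation at C6 by the carboxylic acid, followed by syn β-hydride elimination of H6, which is again the only β-hydrogen. That is the same net retention, and the route is rejoined at trimethylsilyl ether 26.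

Step 16 comes second. Oligomerisation may compete with ring closure, the ruthenium carbene may be trapped by the enol-lactone alkene, and heat or ruthenium hydrides may isomerise the acyclic E enol lactone before the ring closes. The fallback closes the carbocycle before the enol lactone is unveiled. It sets out from phenylselenolactone 24, isolated by stopping step 15 before the peroxide is added. Ring-closing metathesis under the conditions of step 16 gives the macrocyclic phenylselenolactone F2. Treatment with H2O2 and pyridine and a citric acid work-up then performs the syn elimination inside the ring and returns to the route at 28.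

Step 13 comes third. The hindered alkyne may be reduced only sluggishly, the vinylic bromine may be lost reductively, or reduction may go too far. The fallback brings the Z alkene in by cross-coupling instead of by reduction. It sets out from alkyne 13, which undergoes rhodium-catalysed trans-hydroboration ([Rh(cod)Cl]2, PiPr3, Et3N, pinacolborane, cyclohexane) to give the (Z)-alkenylboronate F3. Suzuki–Miyaura coupling with 7 at the triflate (PdCl2(dppf), K3PO4, THF–H2O, rt) gives the dienyl bromobutenolide F4. Reduction with iBu2AlH as in step 12 then returns to the route at 18.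

**Further compounds**
F1 | step 15 | free dienoic acid (carboxyl on C11 cis to C6; C5=C6 Z; silyl ethers as in 20) | CC(C)(C)[Si](C)(C)OC/C(C(=O)O)=C(\[C@H](O[Si](C)(C)C)CC(C)=C)/C=C\[C@@](C)(O[Si](CC)(CC)CC)C[C@@H](O[Si](CC)(CC)CC)C=C
F2 | step 16 | macrocyclic phenylselenolactone (ten-membered ring closed at C1=C10; C5 SePh; C6 sp3; C8 O-TMS) | C[Si](C)(C)O[C@@H]1C/C(C)=C\[C@H](O[Si](CC)(CC)CC)C[C@](C)(O[Si](CC)(CC)CC)[C@@H]([Se]c3ccccc3)[C@@H]2OC(=O)C(CO[Si](C)(C)C(C)(C)C)=C21
F3 | step 13 | (Z)-alkenyl pinacolboronate of 13 | CC1(C)OB(/C=C\[C@@](C)(O[Si](CC)(CC)CC)C[C@@H](O[Si](CC)(CC)CC)C=C)OC1(C)C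
F4 | step 13 | (R)-3-bromo-5-(2-methylallyl)-4-[(1Z,3S,5R)-3-methyl-3,5-bis(triethylsilyloxy)hepta-1,6-dien-1-yl]furan-2(5H)-one | C=C(C)C[C@H]1OC(=O)C(Br)=C1/C=C\[C@@](C)(O[Si](CC)(CC)CC)C[C@@H](O[Si](CC)(CC)CC)C=C
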